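The cyclohex-2-enone ring is opened at C4–C5 and C6–C1. C5, its nonadecyl chain and C6 come from the silyl enol ether of henicosan-2-one; C1–C4 are C6, C5, C4 and C3 of methyl 2-oxo-2H-pyran-3-carboxylate. A copper bis(oxazoline)-catalysed inverse-electron-demand Diels–Alder reaction joins both bonds at once and sets the C5 carbinol within a bicyclic lactone. It exploits the 1,3-relation of the C1 carbonyl and the C5 carbinol across C6 and leaves the C2=C3 alkene in place. The lactone bridge and the ester on C4 are then excised by saponification, oxidation at C1 and double decarboxylation of the vinylogous β-keto diacid; desilylation ends the route.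

Key step: step 3

Remark: the ligand enantiomer is chosen from the square-planar chelate model of copper bis(oxazoline) catalysis and the silyloxy group is assumed to go endo; the sense has to be confirmed on the first batch of 7, and the enantiomeric ligand is equally available.

Step 1
Reactants: 1 icosanoic acid (arachidic acid)
Product: 3 henicosan-2-one, via dilithium henicosane-2,2-diolate 2 (not isolated)
Conditions: MeLi (2.2 equiv), THF, 0 °C to rt; then poured into cold 1 M HCl
Reagents that add atoms: methyllithium, C[Li]
Why: The lithium carboxylate takes up one further methyllithium and the dilithium gem-diolate does not collapse before the acidic quench, so the methyl ketone should form without over-addition (ketone synthesis from a carboxylic acid and an organolithium).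

Step 2
Reactants: 3 henicosan-2-one
Product: 5 triethyl[(henicos-1-en-2-yl)oxy]silane, via lithium henicos-1-en-2-olate 4 (not isolated)
Conditions: LiN(iPr)2 (1.1 equiv), THF, −78 °C, slow addition of 3 in THF; then Et3SiCl, −78 to 0 °C
Reagents that add atoms: chlorotriethylsilane, CC[Si](Cl)(CC)CC
Why: Kinetic deprotonation at −78 °C should take place at the methyl group, and O-silylation of the lithium enolate gives the terminal silyl enol ether (kinetic enolate trapping).

Step 3
Reactants: 5 triethyl[(henicos-1-en-2-yl)oxy]silane; 6 methyl 2-oxo-2H-pyran-3-carboxylate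
Product: 7 methyl (1R,4R,8R)-8-nonadecyl-3-oxo-8-[(triethylsilyl)oxy]-2-oxabicyclo[2.2.2]oct-5-ene-4-carboxylate
Conditions: Cu(OTf)2 (10 mol %), (R,R)-tBu-BOX [2,2'-(propane-2,2-diyl)bis((4R)-4-tert-butyl-4,5-dihydrooxazole)] (11 mol %), 4 Å molecular sieves, CH2Cl2, −40 to −10 °C
Reagents that add atoms: none
Why: The lactone and ester carbonyls of 6 chelate the divalent copper centre, which lowers the LUMO of the pyranone, and the nucleophilic CH2 terminus of 5 bonds to C6 of the pyranone while its silyloxy carbon bonds to C3 in a concerted, asynchronous inverse-electron-demand Diels–Alder reaction. The closest known reaction type is the chiral Lewis acid catalysed cycloaddition of 3-carboalkoxy-2-pyranones with vinyl ethers and silyl enol ethers. One ring is closed, the cyclohexene ring, by [4+2] cycloaddition suprafacial on both partners, and the pyranone ring thereby becomes the lactone bridge of the 2-oxabicyclo[2.2.2]octene. C1 and C4 are controlled by the ligand, whose tert-butyl group in the square-planar chelate should shield the pyranone face from which O1, C2 and C3 run counterclockwise, so that 5 adds to the opposite face; C8 is controlled by the endo position of the silyloxy group, syn to the C5=C6 bridge, and this combination maps onto (S) at the carbinol carbon of 12. The step needs regioselectivity, secured by the polarisation of both partners (donor-bearing carbon to the ester-bearing C3), and face and endo selectivity, secured by the twofold-symmetric ligand and by the usual endo preference of the oxygen substituent. Loss of the silyl group from a stepwise zwitterion before ring closure is disfavoured by the triethylsilyl group and the low temperature.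

Step 4
Reactants: 7 methyl (1R,4R,8R)-8-nonadecyl-3-oxo-8-[(triethylsilyl)oxy]-2-oxabicyclo[2.2.2]oct-5-ene-4-carboxylate
Product: 8 (4R,6R)-4-hydroxy-6-nonadecyl-6-[(triethylsilyl)oxy]cyclohex-2-ene-1,1-dicarboxylic acid
Conditions: LiOH·H2O (8 equiv), THF/MeOH/H2O, rt, then 50 °C; then 1 M HCl to pH 3 at 0 °C
Reagents that add atoms: lithium hydroxide, [Li+].[OH-]
Why: Hydroxide should open the strained, doubly activated lactone at room temperature and then saponify the methyl ester on warming, while the silyl ether stays on so that no free alkoxide next to the malonate carbon can start a retro-aldol cleavage; no stereocentre is touched (lactone and ester saponification).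

Step 5
Reactants: 8 (4R,6R)-4-hydroxy-6-nonadecyl-6-[(triethylsilyl)oxy]cyclohex-2-ene-1,1-dicarboxylic acid
Product: 11 (5S)-5-nonadecyl-5-[(triethylsilyl)oxy]cyclohex-2-en-1-one, via 4-oxo diacid 9 (not isolated), via 4-oxo monoacid 10 (not isolated)
Conditions: Dess–Martin periodinane, CH2Cl2, 0 °C to rt; volatiles removed; then toluene, 80 °C
Reagents that add atoms: none
Why: Dess–Martin oxidation should convert only the secondary allylic alcohol into the enone, which turns the gem-diacid into a vinylogous β-keto malonic acid that loses two molecules of CO2 through dienol intermediates on warming, as known for 4-oxocyclohex-2-ene-1-carboxylic acids, with final protonation at the γ-carbon giving the conjugated enone; the silyloxy-bearing carbon is not involved.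

Step 6
Reactants: 11 (5S)-5-nonadecyl-5-[(triethylsilyl)oxy]cyclohex-2-en-1-one
Product: 12 (5S)-5-hydroxy-5-nonadecylcyclohex-2-en-1-one (CNP0103007.1)
Conditions: HF·pyridine, pyridine, THF, 0 °C to rt
Reagents that add atoms: none
Why: Buffered fluoride cleavage of the triethylsilyl ether under weakly acidic conditions should free the tertiary alcohol without base, which avoids β-elimination, retro-aldol opening and aromatisation to the 3-alkylphenol (silyl ether deprotection).

Compound list
1 | icosanoic acid (arachidic acid) | CCCCCCCCCCCCCCCCCCCC(=O)O | starting material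
2 | dilithium henicosane-2,2-diolate | CCCCCCCCCCCCCCCCCCCC(C)(O[Li])O[Li] | intermediate (not isolated)
3 | henicosan-2-one | CCCCCCCCCCCCCCCCCCCC(C)=O | intermediate
4 | lithium henicos-1-en-2-olate | CCCCCCCCCCCCCCCCCCCC(=C)O[Li] | intermediate (not isolated)
5 | triethyl[(henicos-1-en-2-yl)oxy]silane | CCCCCCCCCCCCCCCCCCCC(=C)O[Si](CC)(CC)CC | intermediate
6 | methyl 2-oxo-2H-pyran-3-carboxylate | COC(=O)C1=CC=COC1=O | starting material
7 | methyl (1R,4R,8R)-8-nonadecyl-3-oxo-8-[(triethylsilyl)oxy]-2-oxabicyclo[2.2.2]oct-5-ene-4-carboxylate | O=C1O[C@H]2C=C[C@]1(C(=O)OC)[C@@](O[Si](CC)(CC)CC)(CCCCCCCCCCCCCCCCCCC)C2 | intermediate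
8 | (4R,6R)-4-hydroxy-6-nonadecyl-6-[(triethylsilyl)oxy]cyclohex-2-ene-1,1-dicarboxylic acid | OC(=O)C1(C(=O)O)C=C[C@H](O)C[C@]1(O[Si](CC)(CC)CC)CCCCCCCCCCCCCCCCCCC | intermediate
9 | (6R)-6-nonadecyl-4-oxo-6-[(triethylsilyl)oxy]cyclohex-2-ene-1,1-dicarboxylic acid | OC(=O)C1(C(=O)O)C=CC(=O)C[C@]1(O[Si](CC)(CC)CC)CCCCCCCCCCCCCCCCCCC | intermediate (not isolated)
10 | (6R)-6-nonadecyl-4-oxo-6-[(triethylsilyl)oxy]cyclohex-2-ene-1-carboxylic acid (both C1 epimers) | OC(=O)C1C=CC(=O)C[C@]1(O[Si](CC)(CC)CC)CCCCCCCCCCCCCCCCCCC | intermediate (not isolated)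
11 | (5S)-5-nonadecyl-5-[(triethylsilyl)oxy]cyclohex-2-en-1-one | CCCCCCCCCCCCCCCCCCC[C@]1(O[Si](CC)(CC)CC)CC=CC(=O)C1 | intermediate
12 | (5S)-5-hydroxy-5-nonadecylcyclohex-2-en-1-one | CCCCCCCCCCCCCCCCCCC[C@]1(O)CC=CC(=O)C1 | target

Total step count: 6. Longest linear sequence: 6 steps (1 to 12).

Steps most likely to fail

Step 3. Face selectivity or endo/exo selectivity of the cycloaddition may be too low, or the enol ether may add in a Michael sense and lose its silyl group without closing the ring. The fallback sets out from 5 and comes back to the route at 10. Compound 5 is heated with commercial 3-bromo-2H-pyran-2-one in toluene at 90 °C, a thermal cycloaddition of the same regiochemistry that needs no catalyst, and the endo adduct, the racemic bromo lactone F1, is separated. Bu3SnH with AIBN in toluene at 80 °C removes the bridgehead bromine to give the racemic lactone F2, and K2CO3 in methanol opens it to the racemic hydroxy ester F3. Esterification of F3 with (S)-2-methoxy-2-phenylacetic acid (DCC, DMAP, CH2Cl2) gives two diastereomers, and chromatography separates the wanted mandelate F4 from the unwanted mandelate F5. LiOH in aqueous THF, then acid, cleaves both ester groups of F4 to the single-enantiomer hydroxy acid F6. Dess–Martin oxidation of F6 gives 10, which is decarboxylated to 11 as in step 5.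

Step 5. The second decarboxylation may be slow, and the dienol on its path may lose triethylsilanol and aromatise when the mixture is forced. The fallback sets out from 10 and comes back at 11. The oxidation is run as before and the mixture is kept at or below 40 °C, so that only the first CO2 is lost and 10 can be isolated. Coupling of 10 with N-hydroxypyridine-2-thione (DCC, CH2Cl2, dark) gives the thiohydroxamate ester F8. Irradiation with visible light in the presence of tBuSH at room temperature (Barton decarboxylation) removes the carboxyl group by a radical path that does not pass through a dienol. Any β,γ-enone formed by hydrogen transfer to the other end of the allylic radical should move into conjugation on silica, so that 11 results.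

Step 4. Saponification may stall at the hindered half-ester, and forcing it may cleave the silyl ether and open the ring by retro-aldol fragmentation. The fallback sets out from 7 and comes back at 8. Lithium propanethiolate in HMPA at room temperature removes the methyl group by SN2 attack at the methyl carbon, not at the hindered carbonyl, and gives the lactone acid F7 with the lactone still closed. LiOH in aqueous THF at room temperature then opens only the lactone, and acidification gives 8.

Further compounds
F1 | step 3 | rac-(1R,4S,8R)-4-bromo-8-nonadecyl-8-[(triethylsilyl)oxy]-2-oxabicyclo[2.2.2]oct-5-en-3-one (one enantiomer drawn) | O=C1O[C@H]2C=C[C@]1(Br)[C@@](O[Si](CC)(CC)CC)(CCCCCCCCCCCCCCCCCCC)C2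
F2 | step 3 | rac-(1R,4R,8R)-8-nonadecyl-8-[(triethylsilyl)oxy]-2-oxabicyclo[2.2.2]oct-5-en-3-one (one enantiomer drawn) | O=C1O[C@H]2C=C[C@@H]1[C@@](O[Si](CC)(CC)CC)(CCCCCCCCCCCCCCCCCCC)C2
F3 | step 3 | methyl rac-(1R,4R,6R)-4-hydroxy-6-nonadecyl-6-[(triethylsilyl)oxy]cyclohex-2-ene-1-carboxylate (one enantiomer drawn) | COC(=O)[C@@H]1C=C[C@H](O)C[C@]1(O[Si](CC)(CC)CC)CCCCCCCCCCCCCCCCCCC
F4 | step 3 | methyl (1R,4R,6R)-4-{[(2S)-2-methoxy-2-phenylacetyl]oxy}-6-nonadecyl-6-[(triethylsilyl)oxy]cyclohex-2-ene-1-carboxylate | COC(=O)[C@@H]1C=C[C@H](OC(=O)[C@@H](OC)c2ccccc2)C[C@]1(O[Si](CC)(CC)CC)CCCCCCCCCCCCCCCCCCC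
F5 | step 3 | methyl (1S,4S,6S)-4-{[(2S)-2-methoxy-2-phenylacetyl]oxy}-6-nonadecyl-6-[(triethylsilyl)oxy]cyclohex-2-ene-1-carboxylate | COC(=O)[C@H]1C=C[C@@H](OC(=O)[C@@H](OC)c2ccccc2)C[C@@]1(O[Si](CC)(CC)CC)CCCCCCCCCCCCCCCCCCC
F6 | step 3 | (1R,4R,6R)-4-hydroxy-6-nonadecyl-6-[(triethylsilyl)oxy]cyclohex-2-ene-1-carboxylic acid | OC(=O)[C@@H]1C=C[C@H](O)C[C@]1(O[Si](CC)(CC)CC)CCCCCCCCCCCCCCCCCCC
F7 | step 4 | (1R,4R,8R)-8-nonadecyl-3-oxo-8-[(triethylsilyl)oxy]-2-oxabicyclo[2.2.2]oct-5-ene-4-carboxylic acid | O=C1O[C@H]2C=C[C@]1(C(=O)O)[C@@](O[Si](CC)(CC)CC)(CCCCCCCCCCCCCCCCCCC)C2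
F8 | step 5 | 2-thioxopyridin-1(2H)-yl (6R)-6-nonadecyl-4-oxo-6-[(triethylsilyl)oxy]cyclohex-2-ene-1-carboxylate | S=C1C=CC=CN1OC(=O)C1C=CC(=O)C[C@]1(O[Si](CC)(CC)CC)CCCCCCCCCCCCCCCCCCC
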